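**Plan**
1. Retrosynthesis: the C1–C5 bond of the hydroazulenone is returned to C5–C10 (a 1,2-shift run backwards), which unveils an all-cis cis-decalin-1,5,10-triol 1-tosylate. Then the C5–O/C10–O bonds (alkene dihydroxylation), C12–C13 (B-alkyl Suzuki), C1–O (enone β-borylation), the second C4 methyl, C4=C5/C1–C10 (Robinson annulation) and C9–C11 (cuprate addition) are cut.
2. Forward: chiral cyclohexenone (ring B) → quaternary C9 → ring A annulated to the decalin → gem-dimethyl and linear dienone → oxygens at C1 and C3 → butenolide → oxygens at C5 and C10 → tosylate → in the last step ring B grows to the cycloheptanone while ring A shrinks to the cyclopentane.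
3. Enabling feature: the tertiary carbinol C10 sits between the sulfonate carbon C1 and the hydroxylated ring-fusion carbon C5. With the 1α-tosylate equatorial, the fusion bond C5–C10 (shared by ring A, C1–C5 + C10, and ring B, C5–C10) is anti-periplanar to C1–O, so C5 moves from C10 to C1 and C10 becomes the ketone. The shift also fixes which of the two possible β-hydroxy ketone skeletons forms.
4. Stereochemistry: C8 by amine-catalysed asymmetric enone isomerisation; C9 by cuprate addition anti to the C8 methyl; C1 by ligand-controlled Cu–B addition (inverted later); C3 by CBS reduction; C5/C10 by hydroxyl-directed osmylation. In the key step C5 migrates with retention and C1 is inverted, giving the trans-fused 1β-H junction.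

Key step: step 12

Remark (locants used throughout): decalin carbons are C1–C10 with C5 and C10 at the ring fusion; C4 carries the gem-dimethyl group, C8 a methyl, C9 a methyl and the chain C11–C12; α is the face of the C8 and C9 methyl groups; the same locants are kept in the target, where ring B plus C1 is the seven-membered ring and C1–C5 the five-membered ring.
Remark (assumption): in steps 2 and 7 the catalyst antipode that gives the stated configuration is used; which antipode that is would be settled by a test reaction.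

Step 1
Reactants: 1 3,4-dimethylanisole
Product: 3 3,4-dimethylcyclohex-3-en-1-one, via dihydroanisole 2 (not isolated)
Conditions: Li, NH3(l), t-BuOH, THF, −78 → −33 °C; then (CO2H)2, MeOH/H2O, rt
Reagents that add atoms: water, O
Why: Birch reduction leaves the methoxy- and methyl-bearing carbons sp2 (1,4-diene 2), and mild enol ether hydrolysis should give the non-conjugated ketone without moving the tetrasubstituted double bond.

Step 2
Reactants: 3 3,4-dimethylcyclohex-3-en-1-one
Product: 4 (R)-3,4-dimethylcyclohex-2-en-1-one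
Conditions: 9-amino-9-deoxy-epi-cinchona primary amine (10 mol %, quinine or quinidine series as needed for 4R), ArCO2H co-catalyst (20 mol %), PhMe, −25 °C
Reagents that add atoms: none
Why: amine-catalysed asymmetric alkene isomerisation of a β,γ- to an α,β-unsaturated cyclohexenone, in which the dienamine is protonated enantioselectively at the γ-carbon and so sets the methyl-bearing stereocentre (later C8).

Step 3
Reactants: 4 (R)-3,4-dimethylcyclohex-2-en-1-one; 5 vinylmagnesium bromide
Product: 6 (3S,4R)-3-ethenyl-3,4-dimethyl-1-(trimethylsilyloxy)cyclohex-1-ene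
Conditions: CuBr·SMe2 (10 mol %), TMSCl, HMPA, THF, −78 °C; Et3N, pentane work-up
Reagents that add atoms: chlorotrimethylsilane, C[Si](C)(C)Cl
Why: copper-catalysed, TMSCl-accelerated conjugate addition in which the vinyl group enters anti to the adjacent methyl, so the new quaternary centre (C9) carries vinyl trans and methyl cis to the C8 methyl, and the enolate is trapped regiospecifically as the silyl enol ether.

Step 4
Reactants: 6 silyl enol ether; 7 ethyl vinyl ketone
Product: 9 bicyclic enone (4,8α,9α-trimethyl-9β-vinyl-octal-4-en-3-one; 10β-H expected), via diketone 8 (not isolated)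
Conditions: Sc(OTf)3 (5 mol %), CH2Cl2, −78 °C, aq. NaHCO3 work-up; then KOH, MeOH, 60 °C
Reagents that add atoms: none
Why: Mukaiyama–Michael addition at the only enol carbon (C10) followed by aldol condensation (Robinson annulation, 6-exo-trig aldol then dehydration) should close ring A; the configuration at C10 is of no consequence because C10 becomes sp2 in step 6.

Step 5
Reactants: 9 bicyclic enone
Product: 10 4,4,8α,9α-tetramethyl-9β-vinyl-octal-5(6)-en-3-one (10β-H)
Conditions: KOt-Bu, t-BuOH/THF, 0 °C; MeI, 0 °C → rt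
Reagents that add atoms: iodomethane, CI
Why: deconjugative α-alkylation, in which the thermodynamic extended dienolate is methylated at C4 to give the 4,4-dimethyl β,γ-unsaturated ketone (any 5(10)-ene isomer converges in step 6).

Step 6
Reactants: 10 gem-dimethyl ketone
Product: 12 4,4,8α,9α-tetramethyl-9β-vinyl-octalin-1,5(10)-dien-3-one, via skipped dienone 11 (not isolated)
Conditions: IBX, DMSO, 70 °C; then DBU, CH2Cl2, rt
Reagents that add atoms: none
Why: IBX dehydrogenation can only occur at C1–C2 because C4 is quaternary, and base-mediated isomerisation through the trienolate should move the remaining double bond into conjugation, giving the linear 2,4-dienone with C5=C10 tetrasubstituted.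

Step 7
Reactants: 12 linear dienone
Product: 13 1α-(pinacolboryl)-4,4,8α,9α-tetramethyl-9β-vinyl-octal-5(10)-en-3-one (1S)
Conditions: B2pin2, CuCl (5 mol %), NaOt-Bu (10 mol %), Josiphos-type diphosphine (6 mol %, antipode for 1S), MeOH (2 equiv), THF, rt
Reagents that add atoms: bis(pinacolato)diboron, CC1(C)OB(OC1(C)C)B1OC(C)(C)C(C)(C)O1
Why: copper-catalysed asymmetric conjugate borylation of an enone, which should add 1,4 at the unhindered β-CH (C1) rather than 1,6 at the fully substituted C5, with the ligand (reinforced by the smaller 9α-methyl flank) placing boron on the α face.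

Step 8
Reactants: 13 β-boryl ketone
Product: 15 4,4,8α,9α-tetramethyl-9β-vinyl-octal-5(10)-ene-1α,3α-diol, via boryl alcohol 14 (not isolated)
Conditions: (S)-Me-CBS (20 mol %), catecholborane, PhMe, −78 → −40 °C; then NaBO3·4H2O, THF/H2O, rt
Reagents that add atoms: sodium perborate, [Na+].[O-]OB=O
Why: CBS reduction with the quaternary C4 as the large group should give the 3R (α) carbinol under reagent control (catecholborane does not hydroborate the vinyl group), and oxidative work-up converts C1–B into C1–OH with retention, which avoids an elimination-prone β-hydroxy ketone.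

Step 9
Reactants: 15 vinyl diol; 16 4-bromofuran-2(5H)-one
Product: 18 butenolide diol (9β-[2-(5-oxo-2,5-dihydrofuran-3-yl)ethyl]-4,4,8α,9α-tetramethyl-octal-5(10)-ene-1α,3α-diol), via alkylborane 17 (not isolated)
Conditions: 9-BBN, THF, rt → 40 °C; then 16, Pd(dppf)Cl2 (5 mol %), AsPh3, K3PO4 (aq.), DMF, rt
Reagents that add atoms: 9-borabicyclo[3.3.1]nonane, B1C2CCCC1CCC2 (its atoms are held by intermediate 17 only)
Why: anti-Markovnikov hydroboration of the only monosubstituted alkene (the tetrasubstituted one is inert) followed by B-alkyl Suzuki–Miyaura coupling with the β-bromobutenolide should forge C12–C13 in the presence of the free diol.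

Step 10
Reactants: 18 butenolide diol
Product: 20 cis-decalin-1α,3α,5α,10α-tetraol, via osmate ester 19 (not isolated)
Conditions: OsO4 (1.05 equiv), TMEDA (1.1 equiv), CH2Cl2, −78 → −20 °C; then Na2SO3 (aq.), THF, 50 °C
Reagents that add atoms: osmium tetroxide, O=[Os](=O)(=O)=O (both new oxygens); TMEDA, CN(C)CCN(C)C (held by intermediate 19 only)
Why: hydrogen-bond-directed dihydroxylation, in which the 1α (allylic) and 3α (homoallylic) hydroxyls deliver OsO4·TMEDA to the α face (also the face of the smaller 9α-methyl) to give the cis-fused 5α,10α-diol, while the electron-poor butenolide alkene should not compete.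

Step 11
Reactants: 20 tetraol
Product: 21 1α-tosylate of 20
Conditions: TsCl, Bu2SnO (5 mol %), Et3N, CH2Cl2, 0 °C → rt
Reagents that add atoms: p-toluenesulfonyl chloride, Cc1ccc(cc1)S(=O)(=O)Cl
Why: tin-mediated regioselective monosulfonylation, in which the stannylene of the cis-1,10-diol activates its secondary oxygen (C1) while the isolated neopentyl C3 hydroxyl and the tertiary hydroxyls stay free.

Step 12
Reactants: 21 tosylate
Product: 22 target, (1S,3R,5S,8R,9S)-3α,5α-dihydroxy-4,4,8α,9α-tetramethyl-9β-[2-(5-oxo-2,5-dihydrofuran-3-yl)ethyl]-1β-H-bicyclo[5.3.0]decan-10-one skeleton (C1 bonded to C5 and C10)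
Conditions: LiClO4, CaCO3, THF, 50 °C
Reagents that add atoms: none
Why: Ionisation of the equatorial C1 tosylate is assisted by the anti-periplanar ring-fusion bond, so C5 shifts from C10 to C1 while the C10 hydroxyl closes to the ketone (pinacol-type 1,2-shift of a 2-hydroxy sulfonate, i.e. a semipinacol rearrangement). The closest known reaction type is the conversion of decalin-1,9-diol monosulfonates into hydroazulenones and the LiClO4/CaCO3-buffered hydroxy-tosylate ring expansion. No ring is closed end to end: through a three-centre bridged transition state ring B takes up C1 and becomes the cycloheptanone, and ring A loses C10 and becomes the cyclopentane. C1 is inverted by backside entry of C5 (giving the 1β-H, trans-fused junction) and C5 migrates with retention, so both centres derive from the α-oxygens set in steps 7 and 10, while C3, C8 and C9 are untouched. The step needs migration of C5 rather than C9 migration, C2–C3 fragmentation, ether closure or elimination. This is secured because, in the favoured cis-decalin chair, the 1α-tosylate is anti-periplanar only to the ring bonds C10–C5 and C2–C3, only C10 offers a tertiary carbinol push (the C3 hydroxyl stays un-ionised under the neutral buffer and would give a less stabilised secondary oxocarbenium), every oxygen is cis to the leaving group and cannot attack from the rear, and no anti β-hydrogen is present.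

**Compound list**
1 | 3,4-dimethylanisole | COc1ccc(C)c(C)c1 | starting material
2 | 1-methoxy-4,5-dimethylcyclohexa-1,4-diene | COC1=CCC(C)=C(C)C1 | intermediate (not isolated)
3 | 3,4-dimethylcyclohex-3-en-1-one | O=C1CCC(C)=C(C)C1 | intermediate
4 | (R)-3,4-dimethylcyclohex-2-en-1-one | C[C@@H]1CCC(=O)C=C1C | intermediate
5 | vinylmagnesium bromide | C=C[Mg]Br | starting material
6 | (3S,4R)-3-ethenyl-3,4-dimethyl-1-(trimethylsilyloxy)cyclohex-1-ene (vinyl trans to the 4-methyl) | C[C@@H]1CCC(O[Si](C)(C)C)=C[C@@]1(C)C=C | intermediate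
7 | ethyl vinyl ketone (pent-1-en-3-one) | C=CC(=O)CC | starting material
8 | (3S,4R)-3-ethenyl-3,4-dimethyl-2-(3-oxopentyl)cyclohexan-1-one (10β-H) | C[C@@H]1CCC(=O)[C@H](CCC(=O)CC)[C@@]1(C)C=C | intermediate (not isolated)
9 | 4,8α,9α-trimethyl-9β-vinyl-octal-4-en-3-one (10β-H) | C[C@@H]1CCC2=C(C)C(=O)CC[C@@H]2[C@@]1(C)C=C | intermediate
10 | 4,4,8α,9α-tetramethyl-9β-vinyl-octal-5(6)-en-3-one (10β-H) | C[C@@H]1CC=C2C(C)(C)C(=O)CC[C@@H]2[C@@]1(C)C=C | intermediate
11 | 4,4,8α,9α-tetramethyl-9β-vinyl-octalin-1,5(6)-dien-3-one (10β-H) | C[C@@H]1CC=C2C(C)(C)C(=O)C=C[C@@H]2[C@@]1(C)C=C | intermediate (not isolated)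
12 | 4,4,8α,9α-tetramethyl-9β-vinyl-octalin-1,5(10)-dien-3-one | C[C@@H]1CCC2=C(C=CC(=O)C2(C)C)[C@@]1(C)C=C | intermediate
13 | 1α-(pinacolboryl)-4,4,8α,9α-tetramethyl-9β-vinyl-octal-5(10)-en-3-one | C[C@@H]1CCC2=C([C@@H](B3OC(C)(C)C(C)(C)O3)CC(=O)C2(C)C)[C@@]1(C)C=C | intermediate
14 | 1α-(pinacolboryl)-4,4,8α,9α-tetramethyl-9β-vinyl-octal-5(10)-en-3α-ol | C[C@@H]1CCC2=C([C@@H](B3OC(C)(C)C(C)(C)O3)C[C@@H](O)C2(C)C)[C@@]1(C)C=C | intermediate (not isolated)
15 | 4,4,8α,9α-tetramethyl-9β-vinyl-octal-5(10)-ene-1α,3α-diol | C[C@@H]1CCC2=C([C@@H](O)C[C@@H](O)C2(C)C)[C@@]1(C)C=C | intermediate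
16 | 4-bromofuran-2(5H)-one | BrC1=CC(=O)OC1 | starting material
17 | B-alkyl-9-BBN adduct of 15 (boron on C12) | C[C@@H]1CCC2=C([C@@H](O)C[C@@H](O)C2(C)C)[C@@]1(C)CCB1C2CCCC1CCC2 | intermediate (not isolated)
18 | 9β-[2-(5-oxo-2,5-dihydrofuran-3-yl)ethyl]-4,4,8α,9α-tetramethyl-octal-5(10)-ene-1α,3α-diol | C[C@@H]1CCC2=C([C@@H](O)C[C@@H](O)C2(C)C)[C@@]1(C)CCC1=CC(=O)OC1 | intermediate
19 | cyclic 5α,10α-osmate ester of 18 (hexavalent osmium, TMEDA chelate) | C[C@@H]1CC[C@]2(O3)[C@@](O[Os-2]35(=O)(=O)[N+](C)(C)CC[N+]5(C)C)([C@@H](O)C[C@@H](O)C2(C)C)[C@@]1(C)CCC1=CC(=O)OC1 | intermediate (not isolated)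
20 | cis-fused 9β-[2-(5-oxo-2,5-dihydrofuran-3-yl)ethyl]-4,4,8α,9α-tetramethyldecalin-1α,3α,5α,10α-tetraol | C[C@@H]1CC[C@]2(O)[C@@](O)([C@@H](O)C[C@@H](O)C2(C)C)[C@@]1(C)CCC1=CC(=O)OC1 | intermediate
21 | 1α-O-tosylate of 20 | C[C@@H]1CC[C@]2(O)[C@@](O)([C@@H](OS(=O)(=O)c3ccc(C)cc3)C[C@@H](O)C2(C)C)[C@@]1(C)CCC1=CC(=O)OC1 | intermediate
22 | target (trans-fused 3α,5α-dihydroxy-hydroazulen-10-one with butenolide side chain) | C[C@@H]1CC[C@]2(O)[C@H](C[C@@H](O)C2(C)C)C(=O)[C@@]1(C)CCC1=CC(=O)OC1 | target

Total steps: 12. Longest linear sequence: 12 steps (1 to 22).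

**Steps most likely to fail**

Step 12. The ionisation may be diverted into fragmentation of the C2–C3 or C5–C10 bond instead of the concerted shift, or may stall. Fallback, setting out from 21 and returning at 22: the C3 hydroxyl is silylated (TESCl, imidazole) to the triethylsilyl ether F1, which removes the C2–C3 pathway. Deprotonation (NaH, THF, 0 °C) then drives alkoxide-induced Grob-type cleavage of C5–C10 to the ten-membered 5,10-diketone F2. Under the same basic conditions F2 should close by transannular aldol addition of the C1 enolate to C5, giving the silyl ether F3 of the target. AcOH/THF/H2O then frees 22.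

Step 10. The osmium reagent may fail to add to the doubly neopentyl tetrasubstituted alkene or may be consumed elsewhere. Fallback, setting out from 12 and returning at 20: the tertiary carbinol is made first and a less hindered trisubstituted alkene is osmylated. The sequence is:
- 1,4-reduction of the C1=C2 bond ([(Ph3P)CuH]6, silane) to the 5(10)-en-3-one F4;
- (S)-CBS reduction to the 3α-alcohol F5;
- hydroxyl-directed epoxidation (VO(acac)2, t-BuOOH) to the 5α,10α-epoxide F6;
- base-mediated epoxide-to-allylic-alcohol isomerisation (Et2AlTMP) to the 1(10)-ene-3α,5α-diol F7, with the 5(6)-ene regioisomer removed;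
- hydroboration to the alkylborane F8 and coupling with 16 to the butenolide F9;
- OsO4·TMEDA dihydroxylation directed by the 5α-hydroxyl, which should give 20.

Step 7. Facial selectivity or 1,4- versus 1,6-regioselectivity of the copper–boryl addition to the hindered dienone may be poor. Fallback, setting out from 12 and returning at 15: Weitz–Scheffer epoxidation (H2O2, NaOH, MeOH, 0 °C) of the less hindered C1=C2 bond gives the 1α,2α-epoxy ketone F10. Reductive opening at the α-carbon with Na[PhSeB(OEt)3] (from PhSeSePh and NaBH4, EtOH, AcOH) gives the 1α-hydroxy ketone F11. Immediate (S)-CBS reduction with catecholborane at low temperature then gives diol 15.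

Further compounds
F1 | step 12 | 3-O-triethylsilyl ether of tosylate 21 | C[C@@H]1CC[C@]2(O)[C@@](O)([C@@H](OS(=O)(=O)c3ccc(C)cc3)C[C@@H](O[Si](CC)(CC)CC)C2(C)C)[C@@]1(C)CCC1=CC(=O)OC1
F2 | step 12 | ten-membered 5,10-diketone with 3α-triethylsilyloxy group | C[C@@H]1CCC(=O)C(C)(C)[C@H](O[Si](CC)(CC)CC)CCC(=O)[C@@]1(C)CCC1=CC(=O)OC1
F3 | step 12 | 3-O-triethylsilyl ether of 22 | C[C@@H]1CC[C@]2(O)[C@H](C[C@@H](O[Si](CC)(CC)CC)C2(C)C)C(=O)[C@@]1(C)CCC1=CC(=O)OC1
F4 | step 10 | 4,4,8α,9α-tetramethyl-9β-vinyl-octal-5(10)-en-3-one | C[C@@H]1CCC2=C(CCC(=O)C2(C)C)[C@@]1(C)C=C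
F5 | step 10 | 4,4,8α,9α-tetramethyl-9β-vinyl-octal-5(10)-en-3α-ol | C[C@@H]1CCC2=C(CC[C@@H](O)C2(C)C)[C@@]1(C)C=C
F6 | step 10 | 5α,10α-epoxy-4,4,8α,9α-tetramethyl-9β-vinyldecalin-3α-ol | C[C@@H]1CC[C@]2(O3)[C@@]3(CC[C@@H](O)C2(C)C)[C@@]1(C)C=C
F7 | step 10 | 4,4,8α,9α-tetramethyl-9β-vinyl-octal-1(10)-ene-3α,5α-diol | C[C@@H]1CC[C@]2(O)C(=CC[C@@H](O)C2(C)C)[C@@]1(C)C=C
F8 | step 10 | B-alkyl-9-BBN adduct of F7 | C[C@@H]1CC[C@]2(O)C(=CC[C@@H](O)C2(C)C)[C@@]1(C)CCB1C2CCCC1CCC2
F9 | step 10 | 9β-[2-(5-oxo-2,5-dihydrofuran-3-yl)ethyl]-4,4,8α,9α-tetramethyl-octal-1(10)-ene-3α,5α-diol | C[C@@H]1CC[C@]2(O)C(=CC[C@@H](O)C2(C)C)[C@@]1(C)CCC1=CC(=O)OC1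
F10 | step 7 | 1α,2α-epoxy-4,4,8α,9α-tetramethyl-9β-vinyl-octal-5(10)-en-3-one | C[C@@H]1CCC2=C([C@H]3O[C@H]3C(=O)C2(C)C)[C@@]1(C)C=C
F11 | step 7 | 1α-hydroxy-4,4,8α,9α-tetramethyl-9β-vinyl-octal-5(10)-en-3-one | C[C@@H]1CCC2=C([C@@H](O)CC(=O)C2(C)C)[C@@]1(C)C=C
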